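**Retrosynthetic overview**
- Feature: two identical, fully substituted 2-hydroxy-5-methoxy-6-methyl-1,4-benzoquinone rings (ring A and ring B) are joined through their C3 atoms by an unbranched, unfunctionalized thirteen-carbon chain c1–c13; there is no stereocentre.
- The chain is cut at c3–c4 and c10–c11: c4–c10 comes from azelaic acid after loss of both carboxyl carbons, and each ring with its three adjoining chain carbons comes from a 4-arylbutanoic acid. Both partners are N-hydroxyphthalimide esters, joined by a two-directional nickel-electrocatalytic doubly decarboxylative coupling.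
- Each quinone travels as a 2,6-bis(methoxymethoxy)-3,5-dimethoxy-4-methylphenyl ring. MOM removal and (NH4)2Ce(NO3)6 oxidation unveil the hydroxyquinone; the mirror symmetry of the ring makes either phenol, and para or ortho oxidation, converge on the same product.
- Arm: 2,6-dimethoxytoluene is dibrominated, hydroxylated and MOM-protected, then lithiated between the two OMOM groups and alkylated with 4-bromo-1,1,1-trimethoxybutane; saponification and esterification follow.
- No ring is formed in the route: both six-membered carbocycles are the benzene ring of 2,6-dimethoxytoluene and are only raised to the quinone oxidation level in the last step.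

Key step: step 8

Remark: the target is treated as the drawn 2-hydroxy-1,4-benzoquinone tautomer. In the twofold steps 1, 2, 3, 7, 9 and 10 both equivalent sites react in one operation and the half-reacted species are not counted separately. Step 7 takes up two molecules of 10, one at each carboxyl group. In step 8 the half-coupled ester is numbered because it is a new redox-active ester that must enter a second coupling.

**Route**

Step 1
Reactants: 1 2,6-dimethoxytoluene
Product: 2 1,5-dibromo-2,4-dimethoxy-3-methylbenzene
Conditions: NBS (2.2 equiv), MeCN, 0 °C to 50 °C, dark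
Reagents that add atoms: N-bromosuccinimide, O=C1CCC(=O)N1Br
Why: Electrophilic aromatic bromination in a polar solvent should go twice, at C3 and C5 of the toluene, each ortho to one methoxy group and para to the other, and leave C4, which is meta to both, untouched.

Step 2
Reactants: 2 1,5-dibromo-2,4-dimethoxy-3-methylbenzene
Product: 3 4,6-dimethoxy-5-methylbenzene-1,3-diol
Conditions: Pd2(dba)3 (cat.), tBuXPhos (cat.), KOH, 1,4-dioxane/H2O, 100 °C, argon; then cold 1 M HCl
Reagents that add atoms: potassium hydroxide, [K+].[OH-]
Why: Palladium-catalysed hydroxylation of aryl bromides (oxidative addition to zerovalent palladium, hydroxide exchange, C–O reductive elimination) should convert both bromides, the bulky biarylphosphine suppressing diaryl ether formation and the exclusion of air protecting the electron-rich diol.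

Step 3
Reactants: 3 4,6-dimethoxy-5-methylbenzene-1,3-diol
Product: 4 1,5-bis(methoxymethoxy)-2,4-dimethoxy-3-methylbenzene
Conditions: NaH, DMF, 0 °C; MOMCl, 0 °C to rt
Reagents that add atoms: chloromethyl methyl ether, COCCl
Why: Williamson-type O-alkylation of both phenoxides should give the bis-MOM ether, which marks the two oxygen atoms destined to become hydroxyl and carbonyl and provides two chelating directing groups for step 4.

Step 4
Reactants: 4 1,5-bis(methoxymethoxy)-2,4-dimethoxy-3-methylbenzene; 5 4-bromo-1,1,1-trimethoxybutane (trimethyl 4-bromoorthobutyrate)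
Product: 8 methyl 4-[2,6-bis(methoxymethoxy)-3,5-dimethoxy-4-methylphenyl]butanoate, via aryllithium 6 (not isolated), via trimethyl orthoester 7 (not isolated)
Conditions: n-BuLi, TMEDA, THF, 0 °C; then 5, 0 °C to rt; then 1 M aq. citric acid, THF, rt
Reagents that add atoms: water, O
Why: Directed ortho-metalation removes the only ring hydrogen, which lies between the two OMOM groups, the aryllithium should displace the primary bromide of 5 in an SN2 alkylation while the orthoester is inert to organolithium, and the brief citric acid work-up hydrolyses the orthoester to the methyl ester at an acidity that aryl MOM ethers tolerate.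

Step 5
Reactants: 8 methyl 4-[2,6-bis(methoxymethoxy)-3,5-dimethoxy-4-methylphenyl]butanoate
Product: 9 4-[2,6-bis(methoxymethoxy)-3,5-dimethoxy-4-methylphenyl]butanoic acid
Conditions: LiOH·H2O, THF/MeOH/H2O, rt; then 1 M HCl to pH 4, 0 °C
Reagents that add atoms: lithium hydroxide, [Li+].[OH-]
Why: Ester saponification should be clean because MOM acetals and aryl methyl ethers are stable to base and to a brief cold acidification to pH 4.

Step 6
Reactants: 9 4-[2,6-bis(methoxymethoxy)-3,5-dimethoxy-4-methylphenyl]butanoic acid; 10 N-hydroxyphthalimide
Product: 11 1,3-dioxoisoindolin-2-yl 4-[2,6-bis(methoxymethoxy)-3,5-dimethoxy-4-methylphenyl]butanoate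
Conditions: DIC, DMAP (cat.), CH2Cl2, rt
Reagents that add atoms: none
Why: Steglich-type carbodiimide esterification of an unhindered primary carboxylic acid with N-hydroxyphthalimide should give the redox-active ester under neutral conditions that leave the acetals intact.

Step 7
Reactants: 12 azelaic acid (nonanedioic acid); 10 N-hydroxyphthalimide
Product: 13 bis(1,3-dioxoisoindolin-2-yl) nonanedioate
Conditions: 10 (2.2 equiv in all), DIC (2.2 equiv), DMAP (cat.), CH2Cl2, rt
Reagents that add atoms: N-hydroxyphthalimide (second molecule of 10), ON1C(=O)c2ccccc2C1=O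
Why: Twofold Steglich-type carbodiimide esterification should convert each of the two unhindered carboxyl groups of the diacid with one molecule of N-hydroxyphthalimide, so that two molecules of 10 are incorporated, and the bis(redox-active ester) is expected to be a crystalline solid that can be purified by recrystallization.

Step 8
Reactants: 13 bis(1,3-dioxoisoindolin-2-yl) nonanedioate; 11 1,3-dioxoisoindolin-2-yl 4-[2,6-bis(methoxymethoxy)-3,5-dimethoxy-4-methylphenyl]butanoate
Product: 15 1,13-bis[2,6-bis(methoxymethoxy)-3,5-dimethoxy-4-methylphenyl]tridecane, via half-coupled ester 14 (not isolated)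
Conditions: 11 (about 6 equiv to 13, two molecules incorporated), NiCl2·6H2O (cat.), 2,2':6',2''-terpyridine (cat.), AgNO3 (substoichiometric), NaI, NMP, Mg anode, RVC cathode, constant current, rt; aq. NH4Cl work-up
Reagents that add atoms: none
Why: Single-electron reduction of each N-acyloxyphthalimide, at the cathode or by low-valent nickel, gives a radical anion that fragments to phthalimide anion, CO2 and a primary alkyl radical; terpyridine-ligated low-valent nickel captures one radical from the arm and one from an azelate terminus, and reductive elimination from the dialkylnickel forms c3–c4, after which half-coupled ester 14 re-enters the same cycle to form c10–c11. The closest known reaction is the nickel-electrocatalytic doubly decarboxylative coupling of two primary alkyl N-hydroxyphthalimide esters, run here at both ends of a diester. No ring is closed and no stereocentre is created. The selectivity needed is cross- over homo-coupling, which the catalyst does not supply, so 11 is used in about threefold excess per terminus to drive each azelate end statistically to the cross product, and the 1,6-diarylhexane dimer and the azelate oligomers should be separable by chromatography because they differ greatly in size and polarity. Chemoselectivity rests on the reductive regime, which leaves the easily oxidized tetraalkoxyarenes and the MOM acetals untouched, and on all radicals being primary and unhindered.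

Step 9
Reactants: 15 1,13-bis[2,6-bis(methoxymethoxy)-3,5-dimethoxy-4-methylphenyl]tridecane
Product: 16 2,2'-(tridecane-1,13-diyl)bis(4,6-dimethoxy-5-methylbenzene-1,3-diol)
Conditions: 3 M HCl, MeOH/THF, 40 °C, argon (degassed)
Reagents that add atoms: none
Why: Acid-catalysed acetal methanolysis should remove all four aryl MOM groups while the aryl methyl ethers are inert, and degassing protects the electron-rich tetraphenol, which is taken on at once.

Step 10
Reactants: 16 2,2'-(tridecane-1,13-diyl)bis(4,6-dimethoxy-5-methylbenzene-1,3-diol)
Product: 17 3,3'-(tridecane-1,13-diyl)bis(2-hydroxy-5-methoxy-6-methylcyclohexa-2,5-diene-1,4-dione), the target CNP0110425.0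
Conditions: (NH4)2Ce(NO3)6 (4.4 equiv), MeCN/H2O, 0 °C
Reagents that add atoms: water, O
Why: Oxidative demethylation of a 4-methoxyphenol by tetravalent cerium (two-electron oxidation of each ring, water attack at the methoxy-bearing carbon, loss of methanol) should give the hydroxyquinone, and because each ring is mirror-symmetric, either phenol, by para or by ortho oxidation followed by tautomerization, leads to the same 2-hydroxy-5-methoxy-1,4-quinone, whose remaining hydroxyl is a vinylogous acid that resists further oxidation at 0 °C.

**Compound list**
1 | 2,6-dimethoxytoluene | Cc1c(OC)cccc1OC | starting material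
2 | 1,5-dibromo-2,4-dimethoxy-3-methylbenzene | Cc1c(OC)c(Br)cc(Br)c1OC | intermediate
3 | 4,6-dimethoxy-5-methylbenzene-1,3-diol | Cc1c(OC)c(O)cc(O)c1OC | intermediate
4 | 1,5-bis(methoxymethoxy)-2,4-dimethoxy-3-methylbenzene | Cc1c(OC)c(OCOC)cc(OCOC)c1OC | intermediate
5 | 4-bromo-1,1,1-trimethoxybutane (trimethyl 4-bromoorthobutyrate) | COC(CCCBr)(OC)OC | starting material
6 | [2,6-bis(methoxymethoxy)-3,5-dimethoxy-4-methylphenyl]lithium | [Li]c1c(OCOC)c(OC)c(C)c(OC)c1OCOC | intermediate
7 | 1,3-bis(methoxymethoxy)-4,6-dimethoxy-5-methyl-2-(4,4,4-trimethoxybutyl)benzene | COCOc1c(CCCC(OC)(OC)OC)c(OCOC)c(OC)c(C)c1OC | intermediate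
8 | methyl 4-[2,6-bis(methoxymethoxy)-3,5-dimethoxy-4-methylphenyl]butanoate | COCOc1c(CCCC(=O)OC)c(OCOC)c(OC)c(C)c1OC | intermediate
9 | 4-[2,6-bis(methoxymethoxy)-3,5-dimethoxy-4-methylphenyl]butanoic acid | COCOc1c(CCCC(=O)O)c(OCOC)c(OC)c(C)c1OC | intermediate
10 | N-hydroxyphthalimide | ON1C(=O)c2ccccc2C1=O | starting material
11 | 1,3-dioxoisoindolin-2-yl 4-[2,6-bis(methoxymethoxy)-3,5-dimethoxy-4-methylphenyl]butanoate | COCOc1c(CCCC(=O)ON2C(=O)c3ccccc3C2=O)c(OCOC)c(OC)c(C)c1OC | intermediate
12 | azelaic acid (nonanedioic acid) | OC(=O)CCCCCCCC(=O)O | starting material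
13 | bis(1,3-dioxoisoindolin-2-yl) nonanedioate | O=C(CCCCCCCC(=O)ON1C(=O)c2ccccc2C1=O)ON1C(=O)c2ccccc2C1=O | intermediate
14 | 1,3-dioxoisoindolin-2-yl 11-[2,6-bis(methoxymethoxy)-3,5-dimethoxy-4-methylphenyl]undecanoate | COCOc1c(CCCCCCCCCCC(=O)ON2C(=O)c3ccccc3C2=O)c(OCOC)c(OC)c(C)c1OC | intermediate
15 | 1,13-bis[2,6-bis(methoxymethoxy)-3,5-dimethoxy-4-methylphenyl]tridecane | COCOc1c(CCCCCCCCCCCCCc2c(OCOC)c(OC)c(C)c(OC)c2OCOC)c(OCOC)c(OC)c(C)c1OC | intermediate
16 | 2,2'-(tridecane-1,13-diyl)bis(4,6-dimethoxy-5-methylbenzene-1,3-diol) | COc1c(C)c(OC)c(O)c(CCCCCCCCCCCCCc2c(O)c(OC)c(C)c(OC)c2O)c1O | intermediate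
17 | 3,3'-(tridecane-1,13-diyl)bis(2-hydroxy-5-methoxy-6-methylcyclohexa-2,5-diene-1,4-dione) | COC1=C(C)C(=O)C(O)=C(CCCCCCCCCCCCCC2=C(O)C(=O)C(C)=C(OC)C2=O)C1=O | target

**Step count**
Total step count: 10. Longest linear sequence: 9 steps (steps 1 to 6, then 8, 9 and 10); step 7 is a one-step side branch.

**Steps most likely to fail, with fallbacks**

Step 8. The two cross-couplings may be outrun by homodimerization of the arm radical, by premature reduction of one azelate terminus to a C–H end, or by oligomerization of the azelate, so that little doubly cross-coupled material forms. Fallback: the chain is brought in as an intact C13 electrophile. Commercial tridecanedioic acid (OC(=O)CCCCCCCCCCCC(=O)O) is reduced with LiAlH4 in THF to tridecane-1,13-diol F1, and an Appel reaction (CBr4, PPh3, CH2Cl2) converts this into 1,13-dibromotridecane F2. Aryllithium 6, generated from 4 as in step 4 and used in excess, is then alkylated at both ends of F2 (THF, 0 °C to rt). The fallback sets out from 4 and comes back to the route at 15.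

Step 2. The second C–O coupling may stall on the electron-rich bromophenoxide, and protodebromination, diaryl ether formation or aerial oxidation of the diol in hot alkali may erode the material. Fallback: the oxygen atoms are introduced through boron. Miyaura borylation of 2 (B2pin2, Pd(dppf)Cl2, KOAc, 1,4-dioxane, 90 °C) should give 2,2'-(4,6-dimethoxy-5-methyl-1,3-phenylene)bis(4,4,5,5-tetramethyl-1,3,2-dioxaborolane) F3, which is oxidized with H2O2 and NaOH in THF at 0 °C. The fallback sets out from 2 and comes back to the route at 3.

Step 10. Oxidation of the free tetraphenol may suffer from phenoxyl radical coupling between rings or chains, or from over-oxidation of the very electron-rich rings. Fallback: the order of unmasking is reversed. Compound 15 is oxidized directly with (NH4)2Ce(NO3)6 in MeCN/H2O at 0 °C; oxidative dealkylation of a para OMOM/OMe pair (both pairs are equivalent by symmetry) should give 3,3'-(tridecane-1,13-diyl)bis[5-methoxy-2-(methoxymethoxy)-6-methylcyclohexa-2,5-diene-1,4-dione] F4. Its vinylogous MOM esters are then cleaved with trifluoroacetic acid in wet CH2Cl2 at 0 °C. The fallback sets out from 15, bypasses 16 and comes back to the route at 17.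

**Further compounds**
F1 | step 8 | tridecane-1,13-diol | OCCCCCCCCCCCCCO
F2 | step 8 | 1,13-dibromotridecane | BrCCCCCCCCCCCCCBr
F3 | step 2 | 2,2'-(4,6-dimethoxy-5-methyl-1,3-phenylene)bis(4,4,5,5-tetramethyl-1,3,2-dioxaborolane) | Cc1c(OC)c(B2OC(C)(C)C(C)(C)O2)cc(B2OC(C)(C)C(C)(C)O2)c1OC
F4 | step 10 | 3,3'-(tridecane-1,13-diyl)bis[5-methoxy-2-(methoxymethoxy)-6-methylcyclohexa-2,5-diene-1,4-dione] | COCOC1=C(CCCCCCCCCCCCCC2=C(OCOC)C(=O)C(C)=C(OC)C2=O)C(=O)C(OC)=C(C)C1=O
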